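**Retrosynthetic overview**

1. Numbering: side chain C1 (OH) to C4 (methyl C15). Ring A (cyclohexene) is C5–C10, with the chain on C5, ester oxygen O6 on C6 and methyl C14 on C10. Ring B (lactone) is C7, C11 (=C13H2), C12 (C=O), O8, C8.
2. Feature: the fully substituted C5=C10 alkene of ring A bears two unlike carbon groups (C4 chain, C14 methyl) and is read as an internal alkyne. C6–C7–C8–C9 with the cis-fused ring B is read as a cyclobutanone annulated to the lactone, so cutting C5–C6 and C9–C10 gives both pieces.
3. End game, backwards: C1 silyl ether off; O6 acylated with (R)-2-methylbutanoic acid; C11=C13 by aminomethylation/elimination on the O6-silylated lactone; C6 carbinol from the C6 ketone.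
4. Pieces: the dione comes from 2,3-dihydrofuran and dichloroketene ([2+2], dechlorination, enzymatic sorting of enantiomers, RuO4). The alkyne comes from (S)-citronellal (aldehyde to alkyne, C-methylation, ozonolysis/reduction, silylation).
5. Ring order: the five-membered ring arrives with dihydrofuran and becomes ring B, the four-membered ring is made by [2+2], and ring A is formed last by two-carbon expansion of the four-membered ring.

Key step: step 9

Assumption: a Prelog-selective alcohol dehydrogenase accepts the oxa-bicyclic ketone as such enzymes accept carbocyclic bicyclo[3.2.0]heptan-6-ones, and commercial (S)-citronellal and (R)-2-methylbutanoic acid are taken as enantiopure.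

**Route**

Step 1
Reactants: 1 2,3-dihydrofuran; 2 trichloroacetyl chloride
Product: 4 (±)-cis-7,7-dichloro-2-oxabicyclo[3.2.0]heptan-6-one, via dichloroketene 3 (not isolated)
Conditions: Zn–Cu couple, Et2O/DME, slow addition of 2, 0 °C → rt
Reagents that add atoms: none
Why: Thermal [2+2] ketene–enol ether cycloaddition: the nucleophilic β-carbon of the enol ether bonds to the ketene carbonyl carbon, which places the ketone next to the all-carbon bridgehead and CCl2 next to the O-bearing bridgehead, and suprafacial addition to the ring alkene allows only the cis fusion (racemic).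

Step 2
Reactants: 4 (±)-cis-7,7-dichloro-2-oxabicyclo[3.2.0]heptan-6-one
Product: 5 (±)-cis-2-oxabicyclo[3.2.0]heptan-6-one
Conditions: Zn dust, NH4Cl, MeOH, rt
Reagents that add atoms: none
Why: Zinc-mediated reductive dechlorination of an α,α-dichloroketone through its zinc enolate, run near neutrality so that the β-alkoxy cyclobutanone neither opens nor eliminates and the bridgeheads stay as set.

Step 3
Reactants: 5 (±)-cis-2-oxabicyclo[3.2.0]heptan-6-one
Product: 6 (1R,5S,6S)-2-oxabicyclo[3.2.0]heptan-6-ol (endo alcohol)
Conditions: Prelog-selective alcohol dehydrogenase (for example ADH-A from Rhodococcus ruber), NAD+ (cat.), i-PrOH (10 vol %), phosphate buffer pH 7, 30 °C; chromatography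
Reagents that add atoms: none
Why: Enzymatic carbonyl reduction that sorts the enantiomers (Prelog rule, known for bicyclo[3.2.0]heptan-6-ones): hydride goes to the Re face of C6 in both enantiomers, so the (1R,5R)-ketone should give the endo (6S)-alcohol 6 and the (1S,5S)-ketone the exo (6S)-alcohol, and separation of these diastereomers fixes the absolute configuration of the later C7 and C8.

Step 4
Reactants: 6 (1R,5S,6S)-2-oxabicyclo[3.2.0]heptan-6-ol
Product: 8 (1R,5R)-2-oxabicyclo[3.2.0]heptane-3,6-dione, via keto ether 7 (not isolated)
Conditions: RuCl3·xH2O (5 mol %), NaIO4 (4 equiv), EtOAc/MeCN/H2O, rt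
Reagents that add atoms: sodium periodate, [Na+].[O-]I(=O)(=O)=O
Why: Catalytic RuO4 oxidation takes the secondary alcohol to the ketone and the ether methylene C3 to the lactone carbonyl, the only other α-oxy C–H being a cyclobutane bridgehead bond β to the ketone and thus deactivated, and the bridgeheads cannot scramble because a trans-fused bicyclo[3.2.0] skeleton is out of reach.

Step 5
Reactants: 9 (S)-citronellal
Product: 11 (S)-3,7-dimethyloct-6-en-1-yne, via enol nonaflate 10 (not isolated)
Conditions: n-C4F9SO2F (1.3 equiv), phosphazene base P2-Et (2.4 equiv, slow addition), DMF, −20 °C → rt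
Reagents that add atoms: none
Why: One-pot nonaflation–elimination of an enolisable aldehyde: the enolate is O-sulfonylated to the alkenyl nonaflate and a second equivalent of base removes the sulfonic acid by E2, which turns CH2–CHO into C≡CH without change in carbon count, and the stereocentre (later C4) lies β to the carbonyl group and is never deprotonated.

Step 6
Reactants: 11 (S)-3,7-dimethyloct-6-en-1-yne
Product: 13 (S)-2,6-dimethylnon-2-en-7-yne, via lithium acetylide 12 (not isolated)
Conditions: n-BuLi, THF, −78 °C; MeI, −78 °C → rt
Reagents that add atoms: iodomethane, CI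
Why: SN2 alkylation of a lithium acetylide with methyl iodide brings in C14, the acetylenic proton being the only one acidic enough for n-BuLi at this temperature.

Step 7
Reactants: 13 (S)-2,6-dimethylnon-2-en-7-yne
Product: 15 (S)-4-methylhept-5-yn-1-ol, via aldehyde 14 (not isolated)
Conditions: O3, CH2Cl2/MeOH, Sudan Red 7B as end-point dye, −78 °C; NaBH4, −78 °C → rt
Reagents that add atoms: ozone, [O-][O+]=O
Why: Chemoselective Criegee ozonolysis with reductive work-up: the electron-rich trisubstituted alkene takes up ozone much faster than the alkyne, and NaBH4 reduces the peroxidic material and the aldehyde to the C1 alcohol without touching C4.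

Step 8
Reactants: 15 (S)-4-methylhept-5-yn-1-ol
Product: 16 tert-butyl{[(4S)-4-methylhept-5-yn-1-yl]oxy}diphenylsilane
Conditions: TBDPSCl, imidazole, CH2Cl2, 0 °C → rt
Reagents that add atoms: tert-butyl(chloro)diphenylsilane, CC(C)(C)[Si](Cl)(c1ccccc1)c1ccccc1
Why: Standard silylation of a primary alcohol, with TBDPS chosen because it must outlast the later acidic removal of a triethylsilyl group.

Step 9
Reactants: 8 (1R,5R)-2-oxabicyclo[3.2.0]heptane-3,6-dione; 16 tert-butyl{[(4S)-4-methylhept-5-yn-1-yl]oxy}diphenylsilane
Product: 17 (3aR,7aR)-5-[(2S)-5-(tert-butyldiphenylsilyloxy)pentan-2-yl]-6-methyl-3,3a,7,7a-tetrahydro-1-benzofuran-2,4-dione (cis-fused lactone enone with C6 ketone)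
Conditions: Ni(cod)2 (10 mol %) premixed with the base-free carbene IPr*OMe, 1,3-bis[2,6-bis(diphenylmethyl)-4-methoxyphenyl]imidazol-2-ylidene (10 mol %), 16 (1.3 equiv), toluene, 45 °C, inert atmosphere; short plug of neutral silica, used at once
Reagents that add atoms: none
Why: Proposed new method: zerovalent nickel carrying one very large carbene should bind the C6 carbonyl of 8 and alkyne 16 and couple them oxidatively to a spiro oxanickelacyclopentene (C5–C6 bond), after which β-carbon elimination breaks the strained C6–C9 bond to a seven-membered nickelacycle with nickel between C9 and C10 and reductive elimination forms C9–C10. The closest known reaction type is the intermolecular insertion of internal alkynes into simple cyclobutanones with zerovalent nickel and a phosphine, joined here to the ligand-size reversal of alkyne orientation known from nickel-catalysed reductive aldehyde–alkyne coupling; neither has been shown on a 2-substituted 3-acyloxycyclobutanone or with the larger alkyne substituent ending next to the carbonyl group. Ring A is closed as a formal (4+2) two-carbon ring expansion, its last bond by C(sp3)–C(sp2) reductive elimination from the seven-membered metallacycle, and the syn addition across the alkyne places C6 and C9 cis on C5=C10 as the six-membered ring requires. No stereocentre is created: no bond to C7 or C8 is broken, so the cis fusion of ring B set in 8 is carried over, and C4 is a spectator. Orientation is secured by the contrast between the methyl group and the α-branched C4 substituent of 16, which the wall of the carbene forces away from nickel and hence onto the carbon that bonds to C6, and the choice of bond by the contrast between the methylene C9 (primary alkylnickel, exposed) and the methine C7 (secondary, shielded by ring B). β-Acyloxy elimination from the C9–nickel stage and loss of O8 from 17 are countered by the fast reductive elimination that a bulky ligand enforces, by the absence of free base and by immediate use of 17 in step 10.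

Step 10
Reactants: 17 cis-fused lactone enone
Product: 18 (3aS,4R,7aR)-5-[(2S)-5-(tert-butyldiphenylsilyloxy)pentan-2-yl]-4-hydroxy-6-methyl-3a,4,7,7a-tetrahydro-1-benzofuran-2(3H)-one (H6/H7/H8 all cis)
Conditions: CeCl3·7H2O (1.2 equiv), NaBH4 (1.1 equiv), MeOH/THF, −78 °C; AcOH/pH 7 buffer quench at −78 °C
Reagents that add atoms: none
Why: Luche 1,2-reduction: the hard cerium-modified borohydride attacks C6 from the convex face of the cis-fused bicycle (the side of H7 and H8, anti to C11), which sets C6 as R with O6 cis to C11 and O8, while the weakly acidic medium at −78 °C should hold back E1cB loss of O8 and migration of the lactone to O6.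

Step 11
Reactants: 18 all-cis allylic alcohol
Product: 19 (3aR,4R,7aR)-5-[(2S)-5-(tert-butyldiphenylsilyloxy)pentan-2-yl]-6-methyl-4-(triethylsilyloxy)-3a,4,7,7a-tetrahydro-1-benzofuran-2(3H)-one
Conditions: TESOTf (1.3 equiv), 2,6-lutidine (2 equiv), CH2Cl2, −78 → 0 °C
Reagents that add atoms: triethylsilyl trifluoromethanesulfonate, CC[Si](CC)(CC)OS(=O)(=O)C(F)(F)F
Why: Silyl ether formation with a silyl triflate and a hindered base is strong enough for the crowded concave O6–H, blocks O6 so that it can neither attack C12 nor consume base in step 12, and is orthogonal to TBDPS.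

Step 12
Reactants: 19 O6-triethylsilyl lactone
Product: 21 (3S,3aR,4R,7aR)-3-[(dimethylamino)methyl] derivative of 19, via lithium enolate 20 (not isolated)
Conditions: LiN(i-Pr)2 (1.15 equiv), THF, −78 °C; CH2=NMe2+ I− (3 equiv), −78 °C → rt
Reagents that add atoms: dimethyl(methylidene)ammonium iodide (Eschenmoser's salt), C=[N+](C)C.[I-]
Why: Mannich-type aminomethylation of the lactone lithium enolate brings in C13; C11–H2 is the only acidic site because the acyl group is deliberately not yet on O6 (an ester there would offer a second enolisable stereocentre and a carbonyl group within reach of the enolate), and the C11 configuration expected from convex-face attack is lost in step 13.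

Step 13
Reactants: 21 C11-(dimethylaminomethyl) lactone
Product: 23 (3aR,4R,7aR)-5-[(2S)-5-(tert-butyldiphenylsilyloxy)pentan-2-yl]-6-methyl-3-methylidene-4-(triethylsilyloxy)-3a,4,7,7a-tetrahydro-1-benzofuran-2(3H)-one, via ammonium iodide 22 (not isolated)
Conditions: MeI (excess), CH2Cl2/MeOH, rt; evaporation; aq NaHCO3/CH2Cl2, rt
Reagents that add atoms: none
Why: N-Methylation followed by Hofmann-type (E1cB) elimination of the amine under bicarbonate gives the exocyclic C11=C13 alkene, the base being too mild to move the double bond into ring B.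

Step 14
Reactants: 23 O6-triethylsilyl methylene lactone
Product: 24 (3aS,4R,7aR)-5-[(2S)-5-(tert-butyldiphenylsilyloxy)pentan-2-yl]-4-hydroxy-6-methyl-3-methylidene-3a,4,7,7a-tetrahydro-1-benzofuran-2(3H)-one
Conditions: PPTS (0.2 equiv), MeOH/CH2Cl2, 0 °C → rt
Reagents that add atoms: none
Why: In this acid-catalysed methanolysis of a silyl ether the triethylsilyl group leaves far faster than the primary TBDPS group, and the buffered acid is too weak to ionise the allylic C6–O bond or to add methanol to the methylene lactone.

Step 15
Reactants: 24 C6 alcohol with methylene lactone; 25 (R)-2-methylbutanoic acid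
Product: 27 (3aR,4R,7aR)-5-[(2S)-5-(tert-butyldiphenylsilyloxy)pentan-2-yl]-6-methyl-3-methylidene-2-oxo-2,3,3a,4,7,7a-hexahydro-1-benzofuran-4-yl (2R)-2-methylbutanoate, via mixed anhydride 26 (not isolated)
Conditions: 25, 2,4,6-trichlorobenzoyl chloride, Et3N, toluene, rt; then 24, DMAP (1.5 equiv), toluene, rt
Reagents that add atoms: none
Why: Yamaguchi esterification: acyl transfer through the acylpyridinium ion reaches even the hindered O6, leaves the C6–O bond intact (retention at C6) and, since no ketene arises from the mixed anhydride, should keep the R centre of the acid.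

Step 16
Reactants: 27 TBDPS-protected ester
Product: 28 CNP0291605.3, (3aR,4R,7aR)-5-[(2S)-5-hydroxypentan-2-yl]-6-methyl-3-methylidene-2-oxo-2,3,3a,4,7,7a-hexahydro-1-benzofuran-4-yl (2R)-2-methylbutanoate
Conditions: HF·pyridine, extra pyridine, THF, 0 °C → rt (polyethylene vessel)
Reagents that add atoms: none
Why: Fluoride-driven Si–O cleavage under buffered, mildly acidic conditions avoids the basic fluoride or alkoxide that could add to the methylene lactone or move the acyl group.

**Compound list**

1 | 2,3-dihydrofuran | C1=COCC1 | starting material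
2 | trichloroacetyl chloride | ClC(Cl)(Cl)C(Cl)=O | starting material
3 | dichloroketene | ClC(Cl)=C=O | intermediate
4 | (±)-cis-7,7-dichloro-2-oxabicyclo[3.2.0]heptan-6-one (racemate, one enantiomer drawn) | C1CO[C@@H]2C(Cl)(Cl)C(=O)[C@H]12 | intermediate
5 | (±)-cis-2-oxabicyclo[3.2.0]heptan-6-one (racemate, one enantiomer drawn) | C1CO[C@@H]2CC(=O)[C@H]12 | intermediate
6 | (1R,5S,6S)-2-oxabicyclo[3.2.0]heptan-6-ol (endo) | C1CO[C@@H]2C[C@H](O)[C@H]12 | intermediate
7 | (1R,5R)-2-oxabicyclo[3.2.0]heptan-6-one | C1CO[C@@H]2CC(=O)[C@H]12 | intermediate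
8 | (1R,5R)-2-oxabicyclo[3.2.0]heptane-3,6-dione | C1C(=O)O[C@@H]2CC(=O)[C@H]12 | intermediate
9 | (S)-citronellal | O=CC[C@@H](C)CCC=C(C)C | starting material
10 | (3S)-3,7-dimethylocta-1,6-dien-1-yl nonafluorobutane-1-sulfonate (E/Z mixture) | FC(F)(F)C(F)(F)C(F)(F)C(F)(F)S(=O)(=O)OC=C[C@@H](C)CCC=C(C)C | intermediate
11 | (S)-3,7-dimethyloct-6-en-1-yne | C#C[C@@H](C)CCC=C(C)C | intermediate
12 | lithium acetylide of 11 | [Li]C#C[C@@H](C)CCC=C(C)C | intermediate
13 | (S)-2,6-dimethylnon-2-en-7-yne | CC#C[C@@H](C)CCC=C(C)C | intermediate
14 | (S)-4-methylhept-5-ynal | CC#C[C@@H](C)CCC=O | intermediate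
15 | (S)-4-methylhept-5-yn-1-ol | CC#C[C@@H](C)CCCO | intermediate
16 | tert-butyl{[(4S)-4-methylhept-5-yn-1-yl]oxy}diphenylsilane | CC#C[C@@H](C)CCCO[Si](c1ccccc1)(c1ccccc1)C(C)(C)C | intermediate
17 | (3aR,7aR)-5-[(2S)-5-(tert-butyldiphenylsilyloxy)pentan-2-yl]-6-methyl-3,3a,7,7a-tetrahydro-1-benzofuran-2,4-dione | C1C(=O)O[C@@H]2CC(C)=C([C@@H](C)CCCO[Si](c3ccccc3)(c3ccccc3)C(C)(C)C)C(=O)[C@H]12 | intermediate
18 | (3aS,4R,7aR)-4-hydroxy lactone, all-cis at C6, C7, C8 | C1C(=O)O[C@@H]2CC(C)=C([C@@H](C)CCCO[Si](c3ccccc3)(c3ccccc3)C(C)(C)C)[C@H](O)[C@H]12 | intermediate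
19 | (3aR,4R,7aR)-4-(triethylsilyloxy) lactone | C1C(=O)O[C@@H]2CC(C)=C([C@@H](C)CCCO[Si](c3ccccc3)(c3ccccc3)C(C)(C)C)[C@H](O[Si](CC)(CC)CC)[C@H]12 | intermediate
20 | lithium enolate of 19 (C11=C12–OLi) | C1=C(O[Li])O[C@@H]2CC(C)=C([C@@H](C)CCCO[Si](c3ccccc3)(c3ccccc3)C(C)(C)C)[C@H](O[Si](CC)(CC)CC)[C@H]12 | intermediate
21 | (3S,3aR,4R,7aR)-3-[(dimethylamino)methyl]-4-(triethylsilyloxy) lactone | CN(C)C[C@H]1C(=O)O[C@@H]2CC(C)=C([C@@H](C)CCCO[Si](c3ccccc3)(c3ccccc3)C(C)(C)C)[C@H](O[Si](CC)(CC)CC)[C@H]12 | intermediate
22 | trimethylammonium iodide of 21 | C[N+](C)(C)C[C@H]1C(=O)O[C@@H]2CC(C)=C([C@@H](C)CCCO[Si](c3ccccc3)(c3ccccc3)C(C)(C)C)[C@H](O[Si](CC)(CC)CC)[C@H]12.[I-] | intermediate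
23 | (3aR,4R,7aR)-3-methylidene-4-(triethylsilyloxy) lactone | C=C1C(=O)O[C@@H]2CC(C)=C([C@@H](C)CCCO[Si](c3ccccc3)(c3ccccc3)C(C)(C)C)[C@H](O[Si](CC)(CC)CC)[C@H]12 | intermediate
24 | (3aS,4R,7aR)-4-hydroxy-3-methylidene lactone | C=C1C(=O)O[C@@H]2CC(C)=C([C@@H](C)CCCO[Si](c3ccccc3)(c3ccccc3)C(C)(C)C)[C@H](O)[C@H]12 | intermediate
25 | (R)-2-methylbutanoic acid | CC[C@@H](C)C(=O)O | starting material
26 | (2R)-2-methylbutanoic 2,4,6-trichlorobenzoic anhydride | CC[C@@H](C)C(=O)OC(=O)c1c(Cl)cc(Cl)cc1Cl | intermediate
27 | TBDPS ether of the target, (3aR,4R,7aR), (2S) in the chain, (2R) in the ester | C=C1C(=O)O[C@@H]2CC(C)=C([C@@H](C)CCCO[Si](c3ccccc3)(c3ccccc3)C(C)(C)C)[C@H](OC(=O)[C@H](C)CC)[C@H]12 | intermediate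
28 | CNP0291605.3 | C=C1C(=O)O[C@@H]2CC(C)=C([C@@H](C)CCCO)[C@H](OC(=O)[C@H](C)CC)[C@H]12 | target

**Step count**

- Total step count: 16.
- Longest linear sequence: 12 steps (steps 1–4, then 9–16). The alkyne branch, steps 5–8 then 9–16, is equally long.

**Steps most likely to fail**

**1. Step 9.**
- The carbonyl carbon may bond to the methyl-bearing alkyne carbon (reversed orientation).
- The alkylnickel stage may undergo β-acyloxy elimination.
- C6–C7 may be cleaved in place of C6–C9.
- Heat may cause loss of O8 followed by aromatisation.
- The alkyne may oligomerise.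

The fallback forms the two bonds one at a time by known chemistry; it sets out from 16 and 8 and comes back at 17. Alkyne 16 is lithiated at its propargylic methyl group C14 (t-BuLi, THF, −78 → −20 °C) to the propargyllithium F1. ClTi(OiPr)3 turns this into the propargyltitanium reagent F2. Such reagents add to carbonyl groups with transposition (SE2'). The strained ketone of 8 (the lactone is left alone at −78 °C) should therefore be attacked from the convex face by the carbon that bears the branched chain. This gives the allenyl cyclobutanol F3, with C5–C6 in place and no question of orientation. [Rh(OH)(cod)]2 with 1,1'-bis(diphenylphosphino)ferrocene in toluene at 60–80 °C then brings about the known ring expansion of 1-allenylcyclobutanols with monovalent rhodium. The rhodium alkoxide undergoes β-carbon elimination at C6–C9 and the alkylrhodium adds to the central allene carbon C10. Protonation with shift of the exocyclic double bond into conjugation turns C14 back into a methyl group, which gives 17.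

**2. Step 10.**
- Hydride may arrive from the concave face.
- The basic borohydride may trigger loss of O8 with aromatisation before reduction.
- The lactone may migrate from O8 to O6 at the alkoxide stage.

The fallback replaces substrate control with ionic hydride by a catalyst-controlled, non-basic Corey–Bakshi–Shibata reduction. It sets out from 17 and comes back at 18. The conditions are (S)-2-methyl-CBS-oxazaborolidine (20 mol %) and catecholborane in toluene at −78 °C. If the tetrasubstituted alkene arm acts as the large group, this catalyst enantiomer delivers hydride to the same face as planned (C6 R). The boron-bound product cannot act as a free alkoxide. No new compound is made.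

**3. Step 3.**
- The available enzymes may reduce the oxa-bicyclic ketone with too little face fidelity.
- The two diastereomeric alcohols may prove hard to separate.

The fallback resolves at the alcohol stage by acyl transfer; it sets out from 5 and comes back at 6. NaBH4 in MeOH at 0 °C reduces 5 from the convex face to the racemic endo alcohol F4. A lipase (Burkholderia cepacia lipase or Candida antarctica lipase B) with vinyl acetate in MTBE at 30 °C is run slightly past half conversion. By the Kazlauskas rule it should acylate the (6R)-enantiomer to the acetate F5 and leave 6, which is separated by chromatography.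

**Further compounds**

F1 | step 9 | [(4S)-7-(tert-butyldiphenylsilyloxy)-4-methylhept-2-yn-1-yl]lithium | [Li]CC#C[C@@H](C)CCCO[Si](c1ccccc1)(c1ccccc1)C(C)(C)C
F2 | step 9 | [(4S)-7-(tert-butyldiphenylsilyloxy)-4-methylhept-2-yn-1-yl]tri(propan-2-yloxy)titanium | CC(C)O[Ti](OC(C)C)(OC(C)C)CC#C[C@@H](C)CCCO[Si](c1ccccc1)(c1ccccc1)C(C)(C)C
F3 | step 9 | (1R,5R,6S)-6-[(4S)-7-(tert-butyldiphenylsilyloxy)-4-methylhepta-1,2-dien-3-yl]-6-hydroxy-2-oxabicyclo[3.2.0]heptan-3-one | C1C(=O)O[C@@H]2C[C@@](O)(C(=C=C)[C@@H](C)CCCO[Si](c3ccccc3)(c3ccccc3)C(C)(C)C)[C@H]12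
F0 | step 10 | none | none
F4 | step 3 | (±)-endo-2-oxabicyclo[3.2.0]heptan-6-ol (racemate, one enantiomer drawn) | C1CO[C@@H]2C[C@H](O)[C@H]12
F5 | step 3 | (1S,5S,6R)-2-oxabicyclo[3.2.0]heptan-6-yl acetate | C1CO[C@H]2C[C@@H](OC(C)=O)[C@@H]12
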